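A flask cannot hold more intermediate A than its scarcer charge can supply, if one substrate and one coupling partner make one intermediate A.

in all of them: coupling partner 1.44 M
- Monday's: substrate 1.8 M; run made earlier
- flask: substrate 1.2 M; time 15 d

- the moment within 15 d at which there is most intermediate A
- the amount of intermediate A, in percent of the substrate charged, at that time

- a reading or a percentage of product counts all its forms, free or not

In the flask, substrate is the limiting reagent, so that bound stands at 100%: the ceiling, the smaller charge over the substrate charged. Monday's run has a lower ceiling, 80.0%, and its readings test the bound.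

Monday's run (percent of the substrate charged)

| time / d | intermediate A / % | product / % |
|---|---|---|
| 0.833 | 48.3 | 1.2 |
| 1.67 | 27.2 | 5.4 |
| 2.50 | 15.8 | 10.6 |
| 4.00 | 5.5 | 22.3 |
| 5.00 | 3.4 | 30.4 |

(each reading ± 1 percentage point)

The intermediate A column falls from its first row, so no row shows the rise. The first and third rows, 48.3% and 15.8%, give a first-order fall of 0.670 /d, a half-life of 1.03 d. Run back to zero time at that rate, the first row reads 84.4%, a figure with the scatter of its rows, close to Monday's ceiling. So the reckoning here commits to this: the flask's peak comes early and stands below 100%, and these rows do not give by how much.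

The forecast puts the peak at 0.28 d (0.12 d to 0.6 d) with 76% (64% to 88%), adding: “No reading shows the rise, so the timing is uncertain.”

The flask gives its peak at 0.342 d, with 72.6%.

    substrate + coupling partner → intermediate A (k = 1.00 × 10⁻⁴ /M/s)
    intermediate A → intermediate B (k = 7.00 × 10⁻⁶ /s)
    intermediate B → product (k = 1.90 × 10⁻⁶ /s)
    intermediate A ⇌ intermediate C (K = 9.60, k = 7.90 × 10⁻⁷ /s)
    substrate + product ⇌ idle adduct, settled at all times (K = 1.30 /M)

The flask's peak is 72.6% of its ceiling, with substrate still at 13.9% at 0.342 d. The neighbour flask, charged with 0.86 M of coupling partner (0.717 equiv), has coupling partner as its limiting reagent, and that charge stands at 0% at 15.0 d. Its ceiling is 71.7%, lower than the flask's. The same share of that ceiling gives 52.1%, and the neighbour flask's peak of intermediate A is 52.3%.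

Readings and results were generated by integration on assumed constants.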